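**Retrosynthetic overview** (core numbered as furo[3,2-c][1,2]dioxin: O1, O2, C3, C4, C4a, O5, C6(=O), C7, C7a; side-chain carbons primed)
1. Target ⇒ bicyclic enal + phenyltetrazolyl sulfone: a Julia–Kocienski olefination makes the C4'=C5' double bond last.
2. Bicyclic enal ⇒ bicyclic methyl peroxyketal + silyl dienol ether of 3-methylbut-2-enal: C3 stays at the ketone oxidation level until a vinylogous Mukaiyama substitution of its peroxycarbenium ion brings in C1'–C4'.
3. Bicyclic peroxyketal ⇒ monocyclic enol lactone carrying an acetone peroxyketal: an acid-catalysed cycloisomerisation forms the C4–C4a bond and closes the 1,2-dioxane onto the finished γ-lactone (ring order: lactone first, dioxane second).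
4. Enabling feature: C3 is a fully substituted peroxy carbon (a masked methyl ketone) whose second methyl group is the ring CH2 C4 and can react as a peroxy-enol; C4a is the oxygen-bearing γ-carbon of the lactone (an acyloxycarbenium site); the O1–O2 bridge from C7a holds both on the cis face of the ring fusion.
5. Enol lactone ⇒ pent-4-ynoic acid ⇒ pent-2-en-4-ynal + 2-hydroperoxy-2-methoxypropane: an amine-catalysed peroxidation sets C7a, which then relays C4a and C3.

Key step: step 6

Assumption: alcohol 1 is used as the pure E isomer, and the (S)-configured amine catalyst is taken to shield the enal face in the usual sense for this catalyst class.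

**Step 1**
Reactants: 1 (E)-pent-2-en-4-yn-1-ol
Product: 2 (E)-pent-2-en-4-ynal
Conditions: MnO2 (10 equiv), CH2Cl2, rt; solution used directly
Reagents that add atoms: none
Why: Allylic oxidation with activated MnO2 is selective for the allylic alcohol and should leave the alkyne and the E double bond untouched (no stereocentre).

**Step 2**
Reactants: 3 2,3-dimethylbut-2-ene
Product: 5 2-hydroperoxy-2-methoxypropane, via acetone O-oxide 4 (not isolated)
Conditions: O3, MeOH–CH2Cl2, −78 °C; kept as a solution
Reagents that add atoms: ozone, [O-][O+]=O; methanol, CO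
Why: Criegee ozonolysis of a tetrasubstituted alkene in methanol, in which the carbonyl oxide is trapped by the solvent as the α-methoxy hydroperoxide (no stereocentre).

**Step 3**
Reactants: 2 (E)-pent-2-en-4-ynal; 5 2-hydroperoxy-2-methoxypropane
Product: 6 (3S)-3-[(2-methoxypropan-2-yl)peroxy]pent-4-ynal
Conditions: 5 (1.5 equiv), (S)-2-[diphenyl(trimethylsilyloxy)methyl]pyrrolidine (10 mol %), toluene, 0 °C; crude product taken on
Reagents that add atoms: none
Why: Iminium-catalysed asymmetric oxa-Michael addition (β-peroxidation) of a hydroperoxide to an enal, in which the diphenyl(silyloxy)methyl group shields one face of the E iminium ion so that the peroxide should add to the Si face of C3 and set 3S.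

**Step 4**
Reactants: 6 (3S)-3-[(2-methoxypropan-2-yl)peroxy]pent-4-ynal
Product: 7 (3S)-3-[(2-methoxypropan-2-yl)peroxy]pent-4-ynoic acid
Conditions: NaClO2, NaH2PO4, 2-methylbut-2-ene, t-BuOH–H2O, 0 °C
Reagents that add atoms: sodium chlorite, [Na+].[O-]Cl=O
Why: Pinnick oxidation works under buffered, weakly acidic conditions that should spare the peroxyketal, the alkyne and the C3 stereocentre, which is not α to the carbonyl group.

**Step 5**
Reactants: 7 (3S)-3-[(2-methoxypropan-2-yl)peroxy]pent-4-ynoic acid
Product: 8 (4S)-4-[(2-methoxypropan-2-yl)peroxy]-5-methylideneoxolan-2-one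
Conditions: AuCl (5 mol %), K2CO3 (10 mol %), MeCN, rt
Reagents that add atoms: none
Why: Gold-catalysed 5-exo-dig cycloisomerisation of a pent-4-ynoic acid gives the γ-methylene lactone under nearly neutral conditions without touching the stereocentre.

**Step 6**
Reactants: 8 (4S)-4-[(2-methoxypropan-2-yl)peroxy]-5-methylideneoxolan-2-one
Product: 10 (4aS,7aS)-3-methoxy-3,4a-dimethyltetrahydrofuro[3,2-c][1,2]dioxin-6(3H)-one (both C3 epimers), via isopropenyl peroxide methoxy lactone 9 (not isolated)
Conditions: TMSOTf (0.2 equiv), 4 Å molecular sieves, CH2Cl2, −78 to −40 °C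
Reagents that add atoms: none
Why: Proposed new method: TMSOTf ionises the 2-methoxyprop-2-yl peroxide to a peroxycarbenium ion that loses a proton to give the isopropenyl peroxide, while the released acid and methoxide convert the enol lactone into the 5-methoxy lactone 9 and then into the lactone acyloxycarbenium ion; the peroxy-enol CH2 attacks this ion, the new peroxycarbenium ion at C3 takes up methoxide and TMSOTf is returned, so the step is an acid-catalysed isomerisation. The closest known reaction types are the Lewis-acid ionisation of monoperoxyketals to peroxycarbenium ions with C–C bond formation to π-nucleophiles, the silyl-triflate conversion of ketals into enol ethers, and Mukaiyama-type additions of enol ethers to lactone-derived acyloxycarbenium ions; new are the peroxy-enol as nucleophile and the closure of a 1,2-dioxane through a C–C bond. The 1,2-dioxane, the only ring closed here, forms by a 6-(enolendo)-exo-trig attack of C4 on C4a. The new stereocentre C4a is controlled by C7a, because the two-atom O–O tether can deliver C4 only to the lactone face that carries the peroxide, which gives the cis ring fusion (4aS); C3 forms as an epimer mixture that is erased in step 8. The step needs C–C bond formation to outrun loss of the C7a proton from the acyloxycarbenium ion and heterolysis of the O–O bond, which the intramolecular six-membered transition state, the low temperature and the absence of any nucleophile other than reversibly bound methoxide should secure.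

**Step 7**
Reactants: 11 3-methylbut-2-enal
Product: 12 tert-butyl(dimethyl){[(1E)-3-methylbuta-1,3-dien-1-yl]oxy}silane
Conditions: TBSOTf, Et3N, CH2Cl2, 0 °C
Reagents that add atoms: tert-butyldimethylsilyl trifluoromethanesulfonate, CC(C)(C)[Si](C)(C)OS(=O)(=O)C(F)(F)F
Why: Soft enolisation (γ-deprotonation) of the enal with a silyl triflate and an amine base gives the silyl dienol ether, whose enol geometry has no consequence later.

**Step 8**
Reactants: 10 (4aS,7aS)-3-methoxy-3,4a-dimethyltetrahydrofuro[3,2-c][1,2]dioxin-6(3H)-one; 12 tert-butyl(dimethyl){[(1E)-3-methylbuta-1,3-dien-1-yl]oxy}silane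
Product: 13 (2E)-4-[(3R,4aS,7aS)-3,4a-dimethyl-6-oxotetrahydrofuro[3,2-c][1,2]dioxin-3(4H)-yl]-3-methylbut-2-enal
Conditions: 12 (1.5 equiv), TMSOTf (0.3 equiv), CH2Cl2, −78 °C
Reagents that add atoms: none
Why: Lewis-acid substitution of a cyclic peroxyketal through its peroxycarbenium ion by the terminal CH2 of a silyl dienol ether (vinylogous Mukaiyama reaction), in which axial attack anti to the C4a methyl group (no 1,3-diaxial clash, both methyl groups equatorial) should set 3R with the new chain cis to O5, and the s-trans diene should give the E enal.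

**Step 9**
Reactants: 14 6-bromohex-1-ene; 15 styrene
Product: 16 [(1E)-6-bromohex-1-en-1-yl]benzene
Conditions: 15 (3 equiv), second-generation Grubbs catalyst RuCl2(=CHPh)(PCy3)(H2IMes) (2 mol %), CH2Cl2, 40 °C
Reagents that add atoms: none
Why: Olefin cross-metathesis of a terminal alkene with excess styrene should give the E styrenyl product and tolerates the alkyl bromide.

**Step 10**
Reactants: 16 [(1E)-6-bromohex-1-en-1-yl]benzene
Product: 17 1-phenyl-5-{[(5E)-6-phenylhex-5-en-1-yl]sulfanyl}-1H-tetrazole
Conditions: 1-phenyl-1H-tetrazole-5-thiol, Et3N, MeCN, rt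
Reagents that add atoms: 1-phenyl-1H-tetrazole-5-thiol, Sc1nnnn1-c1ccccc1
Why: SN2 alkylation of the acidic tetrazole thiol by a primary bromide (no stereocentre).

**Step 11**
Reactants: 17 1-phenyl-5-{[(5E)-6-phenylhex-5-en-1-yl]sulfanyl}-1H-tetrazole
Product: 18 1-phenyl-5-{[(5E)-6-phenylhex-5-en-1-yl]sulfonyl}-1H-tetrazole
Conditions: (NH4)6Mo7O24·4H2O (10 mol %), 30% aq. H2O2, EtOH, 0 °C to rt
Reagents that add atoms: hydrogen peroxide, OO
Why: Molybdate-catalysed sulfide oxidation with H2O2 should give the sulfone without epoxidising the styrene double bond.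

**Step 12**
Reactants: 13 (2E)-4-[(3R,4aS,7aS)-3,4a-dimethyl-6-oxotetrahydrofuro[3,2-c][1,2]dioxin-3(4H)-yl]-3-methylbut-2-enal; 18 1-phenyl-5-{[(5E)-6-phenylhex-5-en-1-yl]sulfonyl}-1H-tetrazole
Product: 19 plakortolide H, (3R,4aS,7aS)-3,4a-dimethyl-3-[(2E,4E,9E)-2-methyl-10-phenyldeca-2,4,9-trien-1-yl]tetrahydrofuro[3,2-c][1,2]dioxin-6(3H)-one
Conditions: 18, KN(SiMe3)2, THF, −78 °C; then 13, −78 °C to rt
Reagents that add atoms: none
Why: Julia–Kocienski olefination (addition of the metallated sulfone, Smiles rearrangement, loss of SO2 and tetrazolate) should form the C4'=C5' double bond E-selectively at low temperature without touching the lactone, the peroxide or the three stereocentres.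

**Compound list**
1 | (E)-pent-2-en-4-yn-1-ol | OC/C=C/C#C | starting material
2 | (E)-pent-2-en-4-ynal | O=C/C=C/C#C | intermediate
3 | 2,3-dimethylbut-2-ene | CC(C)=C(C)C | starting material
4 | acetone O-oxide | CC(C)=[O+][O-] | intermediate
5 | 2-hydroperoxy-2-methoxypropane | COC(C)(C)OO | intermediate
6 | (3S)-3-[(2-methoxypropan-2-yl)peroxy]pent-4-ynal | O=CC[C@@H](C#C)OOC(C)(C)OC | intermediate
7 | (3S)-3-[(2-methoxypropan-2-yl)peroxy]pent-4-ynoic acid | OC(=O)C[C@@H](C#C)OOC(C)(C)OC | intermediate
8 | (4S)-4-[(2-methoxypropan-2-yl)peroxy]-5-methylideneoxolan-2-one | C=C1OC(=O)C[C@@H]1OOC(C)(C)OC | intermediate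
9 | (4S)-5-methoxy-5-methyl-4-[(prop-1-en-2-yl)peroxy]oxolan-2-one (C5 epimers) | COC1(C)OC(=O)C[C@@H]1OOC(C)=C | intermediate
10 | (4aS,7aS)-3-methoxy-3,4a-dimethyltetrahydrofuro[3,2-c][1,2]dioxin-6(3H)-one (C3 epimers) | COC1(C)C[C@]2(C)OC(=O)C[C@@H]2OO1 | intermediate
11 | 3-methylbut-2-enal | CC(C)=CC=O | starting material
12 | tert-butyl(dimethyl){[(1E)-3-methylbuta-1,3-dien-1-yl]oxy}silane | C=C(C)/C=C/O[Si](C)(C)C(C)(C)C | intermediate
13 | (2E)-4-[(3R,4aS,7aS)-3,4a-dimethyl-6-oxotetrahydrofuro[3,2-c][1,2]dioxin-3(4H)-yl]-3-methylbut-2-enal | C/C(=C\C=O)C[C@]1(C)C[C@]2(C)OC(=O)C[C@@H]2OO1 | intermediate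
14 | 6-bromohex-1-ene | BrCCCCC=C | starting material
15 | styrene | C=Cc1ccccc1 | starting material
16 | [(1E)-6-bromohex-1-en-1-yl]benzene | BrCCCC/C=C/c1ccccc1 | intermediate
17 | 1-phenyl-5-{[(5E)-6-phenylhex-5-en-1-yl]sulfanyl}-1H-tetrazole | c1ccc(cc1)/C=C/CCCCSc1nnnn1-c1ccccc1 | intermediate
18 | 1-phenyl-5-{[(5E)-6-phenylhex-5-en-1-yl]sulfonyl}-1H-tetrazole | c1ccc(cc1)/C=C/CCCCS(=O)(=O)c1nnnn1-c1ccccc1 | intermediate
19 | plakortolide H | C/C(=C\C=C\CCC/C=C/c1ccccc1)C[C@]1(C)C[C@]2(C)OC(=O)C[C@@H]2OO1 | target

**Totals**
Total step count: 12. Longest linear sequence: 7 steps (1, 3, 4, 5, 6, 8, 12), starting from 1.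

**Steps most likely to fail**

1. Step 6. The acyloxycarbenium ion may lose the C7a proton, the O–O bond may break heterolytically under acid, or the peroxyketal may ionise with loss of the peroxide, each before the C–C ring closure can occur. The fallback uses known chemistry and closes the dioxane through C–O bonds; it sets out from 8 and comes back at 10.
   - Acid-catalysed methanolysis of 8 (pyridinium p-toluenesulfonate, MeOH) opens the enol lactone and transketalises the peroxyketal to give methyl (3S)-3-hydroperoxy-4-oxopentanoate F1.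
   - Silylation (Et3SiCl, imidazole, CH2Cl2) gives methyl (3S)-4-oxo-3-[(triethylsilyl)peroxy]pentanoate F2.
   - A chelation-controlled Mukaiyama aldol addition of 2-(trimethylsilyloxy)propene (TiCl4, CH2Cl2, −78 °C) follows. TiCl4 bridges the ketone and the peroxy oxygen, attack comes from the side of the C3 hydrogen, and the tertiary alcohol ends up cis to the ester arm. The product is methyl (3S,4S)-4-hydroxy-4-methyl-6-oxo-3-[(triethylsilyl)peroxy]heptanoate F3.
   - Camphorsulfonic acid in MeOH then removes the silyl group and closes both the methyl peroxyketal and the lactone to give 10.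

2. Step 3. The enamine formed after peroxide addition may close onto the O–O bond (epoxidation), the peroxide may add in a 1,6 sense at the alkyne terminus, or the β-peroxy aldehyde may racemise by retro-addition. The fallback replaces the conjugate addition by an SN2 alkylation of the same hydroperoxide; it sets out from 5 and comes back at 6.
   - Asymmetric allylboration of commercial 3-(trimethylsilyl)propynal, using the enantiomer of B-allyldiisopinocampheylborane that delivers the 3R carbinol, gives (3R)-1-(trimethylsilyl)hex-5-en-1-yn-3-ol F4.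
   - K2CO3 in MeOH gives (3R)-hex-5-en-1-yn-3-ol F5.
   - MsCl and Et3N give (3R)-hex-5-en-1-yn-3-yl methanesulfonate F6.
   - Displacement with 5 and CsOH in DMF at 0 °C, with inversion, gives (3S)-3-[(2-methoxypropan-2-yl)peroxy]hex-5-en-1-yne F7.
   - Chemoselective ozonolysis of the alkene (O3, CH2Cl2, −78 °C; then Me2S) gives 6.

3. Step 8. The dienol ether may attack through its α-carbon, the new enal may lose its E geometry, or the peroxyketal may ionise with ring opening. The fallback separates C–C bond formation from the making of the enal; it sets out from 10 and comes back at 13.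
   - Hosomi–Sakurai allylation of 10 with trimethyl(2-methylprop-2-en-1-yl)silane (TMSOTf 0.3 equiv, CH2Cl2, −78 °C) gives (3R,4aS,7aS)-3,4a-dimethyl-3-(2-methylprop-2-en-1-yl)tetrahydrofuro[3,2-c][1,2]dioxin-6(3H)-one F8.
   - Cross-metathesis of F8 with (E)-but-2-enal (second-generation Hoveyda–Grubbs catalyst RuCl2(=CH-C6H4-2-OiPr)(H2IMes), CH2Cl2, 40 °C) gives 13.

**Further compounds**
F1 | step 6 | methyl (3S)-3-hydroperoxy-4-oxopentanoate | COC(=O)C[C@H](OO)C(C)=O
F2 | step 6 | methyl (3S)-4-oxo-3-[(triethylsilyl)peroxy]pentanoate | COC(=O)C[C@H](OO[Si](CC)(CC)CC)C(C)=O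
F3 | step 6 | methyl (3S,4S)-4-hydroxy-4-methyl-6-oxo-3-[(triethylsilyl)peroxy]heptanoate | COC(=O)C[C@H](OO[Si](CC)(CC)CC)[C@@](C)(O)CC(C)=O
F4 | step 3 | (3R)-1-(trimethylsilyl)hex-5-en-1-yn-3-ol | C=CC[C@@H](O)C#C[Si](C)(C)C
F5 | step 3 | (3R)-hex-5-en-1-yn-3-ol | C=CC[C@@H](O)C#C
F6 | step 3 | (3R)-hex-5-en-1-yn-3-yl methanesulfonate | C=CC[C@@H](OS(C)(=O)=O)C#C
F7 | step 3 | (3S)-3-[(2-methoxypropan-2-yl)peroxy]hex-5-en-1-yne | C=CC[C@H](OOC(C)(C)OC)C#C
F8 | step 8 | (3R,4aS,7aS)-3,4a-dimethyl-3-(2-methylprop-2-en-1-yl)tetrahydrofuro[3,2-c][1,2]dioxin-6(3H)-one | C=C(C)C[C@]1(C)C[C@]2(C)OC(=O)C[C@@H]2OO1
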